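**Retrosynthetic overview**
- The quinone ring is not built; it is unmasked last from a 2,3,5,6-tetramethoxyphenyl group by oxidative demethylation, then hydrolysis of the hindered methoxy group.
- The quaternary carbon C1 comes from α-face benzylation of a decalin-1-carbaldehyde enolate with 2,3,5,6-tetramethoxybenzyl bromide, followed by CHO → CH3.
- The decalin comes from an acyclic (2Z,6E)-dienyne: ring A, then ring B, close in one gold-catalysed enyne–ene cascade ended by a 1,5-hydride shift from a benzyl ether. This sets C4a, C8a and C2 and leaves the 5-methylidene group directly.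
- The dienyne comes from nerol: benzyl ether, allylic oxidation, bromide, copper-catalysed coupling with a butynyl Grignard reagent.

**Conventions and assumptions**
- Decalin locants follow the decahydronaphthalene names: C1 carries the side arm, C2 the secondary methyl, C4a–H and C8a–CH3 are the ring-fusion atoms, C5 carries the methylidene. Ring A is C4a–C5–C6–C7–C8–C8a; ring B is C1–C2–C3–C4–C4a–C8a. β is the face of the C8a methyl.
- Step 6 is written for the enantiomer of the digold catalyst that gives the (4aS,8aS) series.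

**Route**

Step 1
Reactants: 1 nerol, (2Z)-3,7-dimethylocta-2,6-dien-1-ol
Product: 2 benzyl (2Z)-3,7-dimethylocta-2,6-dien-1-yl ether
Conditions: NaH, BnBr, THF, 0 °C → rt
Reagents that add atoms: benzyl bromide, BrCc1ccccc1
Why: Williamson ether synthesis (SN2 of the primary allylic alkoxide on benzyl bromide); no stereocentre is made, the (2Z)-alkene is untouched, and the OCH2Ph hydrogens later serve as the internal hydride source of step 6.

Step 2
Reactants: 2 benzyl neryl ether
Product: 3 (2E,6Z)-8-(benzyloxy)-2,6-dimethylocta-2,6-dien-1-ol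
Conditions: SeO2 (0.3 equiv), t-BuOOH (3 equiv), CH2Cl2, 0 °C → rt
Reagents that add atoms: tert-butyl hydroperoxide, CC(C)(C)OO; selenium dioxide (catalytic oxygen carrier), O=[Se]=O
Why: Sharpless–Umbreit allylic oxidation (ene reaction, then [2,3]-sigmatropic shift) attacks the (E)-methyl of the electron-richer terminal alkene and gives the (E)-allylic alcohol, while the alkene next to the ether oxygen is deactivated.

Step 3
Reactants: 3 (2E,6Z)-8-(benzyloxy)-2,6-dimethylocta-2,6-dien-1-ol
Product: 4 benzyl (2Z,6E)-8-bromo-3,7-dimethylocta-2,6-dien-1-yl ether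
Conditions: CBr4, PPh3, CH2Cl2, 0 °C
Reagents that add atoms: carbon tetrabromide, BrC(Br)(Br)Br
Why: Appel bromination of a primary allylic alcohol proceeds by SN2 on the alkoxyphosphonium ion without allylic transposition or loss of alkene geometry.

Step 4
Reactants: 4 benzyl (2Z,6E)-8-bromo-3,7-dimethylocta-2,6-dien-1-yl ether; 5 (4-bromobut-1-yn-1-yl)trimethylsilane
Product: 7 benzyl (2Z,6E)-3,7-dimethyl-12-(trimethylsilyl)dodeca-2,6-dien-11-yn-1-yl ether, via butynyl Grignard reagent 6 (not isolated)
Conditions: 5, Mg, THF, rt; then 4, Li2CuCl4 (3 mol %), THF, −78 °C → 0 °C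
Reagents that add atoms: none
Why: Copper-catalysed Grignard–allylic bromide cross-coupling (Kochi/Schlosser–Fouquet type) substitutes the primary allylic bromide at the α-carbon with retention of the (E)-alkene; the silyl cap keeps the alkyne C–H from quenching the Grignard reagent.

Step 5
Reactants: 7 silyl-capped dienyne
Product: 8 benzyl (2Z,6E)-3,7-dimethyldodeca-2,6-dien-11-yn-1-yl ether
Conditions: K2CO3 (cat.), MeOH, rt
Reagents that add atoms: none
Why: Methanolysis of the alkynyl–silicon bond (protodesilylation) frees the terminal alkyne needed for π-activation; nothing else in the molecule reacts with methoxide.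

Step 6
Reactants: 8 benzyl (2Z,6E)-3,7-dimethyldodeca-2,6-dien-11-yn-1-yl ether
Product: 10 [(1R,2S,4aS,8aS)-2,8a-dimethyl-5-methylidenedecahydronaphthalen-1-yl]methanol, via benzaldehyde hemiacetal 9 (not isolated)
Conditions: DTBM-SEGPHOS(AuCl)2 [C74H100O8P2(AuCl)2] (5 mol %; ligand enantiomer chosen to give 10), AgSbF6 (10 mol %), H2O (2 equiv), CH2Cl2, −30 °C → rt
Reagents that add atoms: none
Why: Proposed new method: cationic monovalent gold binds the terminal alkyne and C6 of the (6E)-alkene attacks its internal carbon (exo-dig, Markovnikov), closing ring A with an exocyclic vinyl-gold; the tertiary cation at the future C8a is then captured by C2 of the (2Z)-alkene through a chair–chair transition state, closing ring B, where anti addition across the E-alkene gives the trans ring fusion and the Z-alkene puts the CH2OBn arm axial on the α face of C1; the resulting tertiary cation at the future decalin C2 is quenched by a 1,5-hydride shift from the OCH2Ph group of that arm through a six-membered transition state that can reach only the α lobe, so the C2 methyl ends β, cis to the C8a methyl; water then adds to the benzylidene oxocarbenium ion, the proton released cleaves the C–Au bond to give the methylidene group and return the catalyst, and hemiacetal 9 falls apart to 10 and benzaldehyde; the chiral bisphosphine–digold pocket selects the enantiotopic face of the (6E)-alkene in the first C–C bond formation; the closest known reaction types are the enantioselective gold-catalysed enyne-initiated polyene cyclisation, the InBr3-promoted alkyne-initiated cyclisation to methylidenecyclohexanes, and hydride-shift (internal redox) quenching of carbocations by benzyl ethers.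

Step 7
Reactants: 10 [(1R,2S,4aS,8aS)-2,8a-dimethyl-5-methylidenedecahydronaphthalen-1-yl]methanol
Product: 11 (1R,2S,4aS,8aS)-2,8a-dimethyl-5-methylidenedecahydronaphthalene-1-carbaldehyde
Conditions: Dess–Martin periodinane, CH2Cl2, 0 °C → rt
Reagents that add atoms: none
Why: Dess–Martin oxidation takes the hindered primary alcohol to the aldehyde under near-neutral conditions that leave the methylidene group alone; the C1 configuration does not matter because C1 becomes planar in step 10.

Step 8
Reactants: 12 1,2,4,5-tetramethoxybenzene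
Product: 14 (2,3,5,6-tetramethoxyphenyl)methanol, via aryllithium 13 (not isolated)
Conditions: n-BuLi, TMEDA, THF, 0 °C; then (CH2O)n, 0 °C → rt; H2O
Reagents that add atoms: formaldehyde (as paraformaldehyde), C=O
Why: Directed ortho-lithiation occurs at the position flanked by two methoxy groups (the two free positions are equivalent), and the aryllithium adds to formaldehyde to give the benzylic alcohol.

Step 9
Reactants: 14 (2,3,5,6-tetramethoxyphenyl)methanol
Product: 15 3-(bromomethyl)-1,2,4,5-tetramethoxybenzene
Conditions: PBr3, Et2O, 0 °C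
Reagents that add atoms: phosphorus tribromide, BrP(Br)Br
Why: Bromination of an electron-rich benzylic alcohol through its phosphite ester is fast at 0 °C; the bromide is used directly because it is very reactive.

Step 10
Reactants: 11 (1R,2S,4aS,8aS)-2,8a-dimethyl-5-methylidenedecahydronaphthalene-1-carbaldehyde; 15 3-(bromomethyl)-1,2,4,5-tetramethoxybenzene
Product: 17 (1S,2S,4aS,8aS)-2,8a-dimethyl-5-methylidene-1-[(2,3,5,6-tetramethoxyphenyl)methyl]decahydronaphthalene-1-carbaldehyde, via potassium enolate 16 (not isolated)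
Conditions: KH, THF, 0 °C; then 15, 0 °C → rt
Reagents that add atoms: none
Why: C-alkylation of an α-branched aldehyde potassium enolate with a soft benzylic bromide creates the quaternary C1; the β (equatorial) approach is flanked by the two axial β-methyls on C2 and C8a, so the electrophile enters from the α (axial) face past only the axial hydrogens on C3 and C4a, giving CH2Ar α and CHO β.

Step 11
Reactants: 17 quaternary aldehyde
Product: 19 3-{[(1R,2S,4aS,8aS)-1,2,8a-trimethyl-5-methylidenedecahydronaphthalen-1-yl]methyl}-1,2,4,5-tetramethoxybenzene, via hydrazone 18 (not isolated)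
Conditions: N2H4·H2O, diethylene glycol, 130 °C; then KOH, 200 °C, Ar
Reagents that add atoms: none
Why: Wolff–Kishner reduction (Huang-Minlon) turns the non-enolisable neopentyl aldehyde into the β-methyl group with no change at any stereocentre; aryl methyl ethers and the isolated methylidene group tolerate hot KOH when air is excluded.

Step 12
Reactants: 19 tetramethoxyaryl decalin
Product: 20 2,5-dimethoxy-3-{[(1R,2S,4aS,8aS)-1,2,8a-trimethyl-5-methylidenedecahydronaphthalen-1-yl]methyl}cyclohexa-2,5-diene-1,4-dione
Conditions: (NH4)2Ce(NO3)6 (2.5 equiv), MeCN/H2O (2:1), 0 °C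
Reagents that add atoms: water, O
Why: Oxidative demethylation by tetravalent cerium turns a para-dimethoxy pair into the para-quinone (both para pairs give the same product by symmetry), with the carbonyl oxygens coming from water; the alkene is not touched at 0 °C.

Step 13
Reactants: 20 dimethoxyquinone
Product: 21 2-hydroxy-5-methoxy-3-{[(1R,2S,4aS,8aS)-1,2,8a-trimethyl-5-methylidenedecahydronaphthalen-1-yl]methyl}cyclohexa-2,5-diene-1,4-dione (target)
Conditions: KOH (2 M aq), MeOH, 0 °C → rt; then 1 M HCl to pH 3
Reagents that add atoms: potassium hydroxide, [K+].[OH-]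
Why: Addition–elimination of hydroxide on a vinylogous ester; the C2 methoxy group, squeezed between the alkylated C3 and a carbonyl, is twisted out of conjugation and reacts first, and the resulting hydroxyquinone anion is too electron-rich for the second methoxy group to be displaced; this selectivity is taken from the endgame I recall for the ilimaquinone series and should be confirmed on a model.

**Compound list**

1 | nerol, (2Z)-3,7-dimethylocta-2,6-dien-1-ol | CC(C)=CCC/C(C)=C\CO | starting material
2 | benzyl (2Z)-3,7-dimethylocta-2,6-dien-1-yl ether | CC(C)=CCC/C(C)=C\COCc1ccccc1 | intermediate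
3 | (2E,6Z)-8-(benzyloxy)-2,6-dimethylocta-2,6-dien-1-ol | OC/C(C)=C/CC/C(C)=C\COCc1ccccc1 | intermediate
4 | benzyl (2Z,6E)-8-bromo-3,7-dimethylocta-2,6-dien-1-yl ether | BrC/C(C)=C/CC/C(C)=C\COCc1ccccc1 | intermediate
5 | (4-bromobut-1-yn-1-yl)trimethylsilane | C[Si](C)(C)C#CCCBr | starting material
6 | [4-(trimethylsilyl)but-3-yn-1-yl]magnesium bromide | C[Si](C)(C)C#CCC[Mg]Br | intermediate
7 | benzyl (2Z,6E)-3,7-dimethyl-12-(trimethylsilyl)dodeca-2,6-dien-11-yn-1-yl ether | C[Si](C)(C)C#CCCC/C(C)=C/CC/C(C)=C\COCc1ccccc1 | intermediate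
8 | benzyl (2Z,6E)-3,7-dimethyldodeca-2,6-dien-11-yn-1-yl ether | C#CCCC/C(C)=C/CC/C(C)=C\COCc1ccccc1 | intermediate
9 | {[(1R,2S,4aS,8aS)-2,8a-dimethyl-5-methylidenedecahydronaphthalen-1-yl]methoxy}(phenyl)methanol, both epimers at the hemiacetal carbon | C=C1CCC[C@@]2(C)[C@H]1CC[C@H](C)[C@H]2COC(O)c1ccccc1 | intermediate
10 | [(1R,2S,4aS,8aS)-2,8a-dimethyl-5-methylidenedecahydronaphthalen-1-yl]methanol (trans-decalin; C8a–CH3 and C2–CH3 β, CH2OH α) | C=C1CCC[C@@]2(C)[C@H]1CC[C@H](C)[C@H]2CO | intermediate
11 | (1R,2S,4aS,8aS)-2,8a-dimethyl-5-methylidenedecahydronaphthalene-1-carbaldehyde | C=C1CCC[C@@]2(C)[C@H]1CC[C@H](C)[C@H]2C=O | intermediate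
12 | 1,2,4,5-tetramethoxybenzene | COc1cc(OC)c(OC)cc1OC | starting material
13 | (2,3,5,6-tetramethoxyphenyl)lithium | [Li]c1c(OC)c(OC)cc(OC)c1OC | intermediate
14 | (2,3,5,6-tetramethoxyphenyl)methanol | OCc1c(OC)c(OC)cc(OC)c1OC | intermediate
15 | 3-(bromomethyl)-1,2,4,5-tetramethoxybenzene | BrCc1c(OC)c(OC)cc(OC)c1OC | intermediate
16 | potassium [(2S,4aS,8aS)-2,8a-dimethyl-5-methylideneoctahydronaphthalen-1(2H)-ylidene]methanolate (enolate geometry not fixed) | C=C1CCC[C@@]2(C)[C@H]1CC[C@H](C)C2=C[O-].[K+] | intermediate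
17 | (1S,2S,4aS,8aS)-2,8a-dimethyl-5-methylidene-1-[(2,3,5,6-tetramethoxyphenyl)methyl]decahydronaphthalene-1-carbaldehyde (CHO β, CH2Ar α) | C=C1CCC[C@@]2(C)[C@H]1CC[C@H](C)[C@@]2(C=O)Cc1c(OC)c(OC)cc(OC)c1OC | intermediate
18 | hydrazone of 17 (C=N geometry not fixed) | C=C1CCC[C@@]2(C)[C@H]1CC[C@H](C)[C@@]2(C=NN)Cc1c(OC)c(OC)cc(OC)c1OC | intermediate
19 | 3-{[(1R,2S,4aS,8aS)-1,2,8a-trimethyl-5-methylidenedecahydronaphthalen-1-yl]methyl}-1,2,4,5-tetramethoxybenzene | C=C1CCC[C@@]2(C)[C@H]1CC[C@H](C)[C@@]2(C)Cc1c(OC)c(OC)cc(OC)c1OC | intermediate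
20 | 2,5-dimethoxy-3-{[(1R,2S,4aS,8aS)-1,2,8a-trimethyl-5-methylidenedecahydronaphthalen-1-yl]methyl}cyclohexa-2,5-diene-1,4-dione | C=C1CCC[C@@]2(C)[C@H]1CC[C@H](C)[C@@]2(C)CC1=C(OC)C(=O)C=C(OC)C1=O | intermediate
21 | 2-hydroxy-5-methoxy-3-{[(1R,2S,4aS,8aS)-1,2,8a-trimethyl-5-methylidenedecahydronaphthalen-1-yl]methyl}cyclohexa-2,5-diene-1,4-dione | C=C1CCC[C@@]2(C)[C@H]1CC[C@H](C)[C@@]2(C)CC1=C(O)C(=O)C=C(OC)C1=O | target

**Step count**
- Total: 13 steps.
- Longest linear sequence: 11 steps (steps 1–7 and 10–13, from nerol). Steps 8–9 make bromide 15 in parallel.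

**Three steps most likely to fail**

Risk 1, step 6. The enantioselective exo-dig closure of ring A with a chiral digold catalyst has no direct precedent, and the hydride-shift ending competes with proton loss and with capture of the cations by water. The fallback replaces catalyst control by resolution. It sets out from dienyne 8, which is cyclised with achiral InBr3 (10 mol %, H2O 2 equiv, CH2Cl2, −20 °C). This gives alcohol 10 as a 1:1 mixture with its antipode [(1S,2R,4aR,8aR)-2,8a-dimethyl-5-methylidenedecahydronaphthalen-1-yl]methanol F1. The mixture is esterified with (2S)-2-methoxy-2-phenylacetic acid (DCC, DMAP, CH2Cl2) to the diastereomers [(1R,2S,4aS,8aS)-2,8a-dimethyl-5-methylidenedecahydronaphthalen-1-yl]methyl (2S)-2-methoxy-2-phenylacetate F2 and [(1S,2R,4aR,8aR)-2,8a-dimethyl-5-methylidenedecahydronaphthalen-1-yl]methyl (2S)-2-methoxy-2-phenylacetate F3. F2 is separated by chromatography or crystallisation and cleaved with LiOH in THF/H2O, which comes back to the route at 10.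

Risk 2, step 10. The enolate carbon sits between a quaternary and a tertiary carbon, so O-benzylation or no reaction may win. The fallback changes the nucleophile to a metalloenamine, which alkylates on carbon only. It sets out from aldehyde 11, which is condensed with cyclohexylamine (MgSO4, CH2Cl2) to N-cyclohexyl-1-[(1R,2S,4aS,8aS)-2,8a-dimethyl-5-methylidenedecahydronaphthalen-1-yl]methanimine F4. LiN(i-Pr)2 in THF at 0 °C gives lithium cyclohexyl{[(2S,4aS,8aS)-2,8a-dimethyl-5-methylideneoctahydronaphthalen-1(2H)-ylidene]methyl}azanide F5. Bromide 15 then alkylates it from the α face, for the same steric reason as in step 10, to N-cyclohexyl-1-{(1S,2S,4aS,8aS)-2,8a-dimethyl-5-methylidene-1-[(2,3,5,6-tetramethoxyphenyl)methyl]decahydronaphthalen-1-yl}methanimine F6. Aqueous oxalic acid hydrolyses F6 and comes back to the route at 17.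

Risk 3, step 11. The aldehyde is doubly neopentyl, so hydrazone formation may be slow and hot KOH may instead cause deformylation or move the methylidene double bond. The fallback removes the oxygen by a radical route under neutral conditions. It sets out from aldehyde 17, which NaBH4 in MeOH reduces to {(1S,2S,4aS,8aS)-2,8a-dimethyl-5-methylidene-1-[(2,3,5,6-tetramethoxyphenyl)methyl]decahydronaphthalen-1-yl}methanol F7. NaH, CS2, then MeI in THF give O-({(1S,2S,4aS,8aS)-2,8a-dimethyl-5-methylidene-1-[(2,3,5,6-tetramethoxyphenyl)methyl]decahydronaphthalen-1-yl}methyl) S-methyl carbonodithioate F8. Bu3SnH and AIBN in xylene at 140 °C (Barton–McCombie deoxygenation) then come back to the route at 19.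

**Further compounds**

F1 | step 6 | [(1S,2R,4aR,8aR)-2,8a-dimethyl-5-methylidenedecahydronaphthalen-1-yl]methanol | C=C1CCC[C@]2(C)[C@@H]1CC[C@@H](C)[C@@H]2CO
F2 | step 6 | [(1R,2S,4aS,8aS)-2,8a-dimethyl-5-methylidenedecahydronaphthalen-1-yl]methyl (2S)-2-methoxy-2-phenylacetate | C=C1CCC[C@@]2(C)[C@H]1CC[C@H](C)[C@H]2COC(=O)[C@@H](OC)c1ccccc1
F3 | step 6 | [(1S,2R,4aR,8aR)-2,8a-dimethyl-5-methylidenedecahydronaphthalen-1-yl]methyl (2S)-2-methoxy-2-phenylacetate | C=C1CCC[C@]2(C)[C@@H]1CC[C@@H](C)[C@@H]2COC(=O)[C@@H](OC)c1ccccc1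
F4 | step 10 | N-cyclohexyl-1-[(1R,2S,4aS,8aS)-2,8a-dimethyl-5-methylidenedecahydronaphthalen-1-yl]methanimine | C=C1CCC[C@@]2(C)[C@H]1CC[C@H](C)[C@H]2C=NC1CCCCC1
F5 | step 10 | lithium cyclohexyl{[(2S,4aS,8aS)-2,8a-dimethyl-5-methylideneoctahydronaphthalen-1(2H)-ylidene]methyl}azanide | C=C1CCC[C@@]2(C)[C@H]1CC[C@H](C)C2=C[N-]C1CCCCC1.[Li+]
F6 | step 10 | N-cyclohexyl-1-{(1S,2S,4aS,8aS)-2,8a-dimethyl-5-methylidene-1-[(2,3,5,6-tetramethoxyphenyl)methyl]decahydronaphthalen-1-yl}methanimine | C=C1CCC[C@@]2(C)[C@H]1CC[C@H](C)[C@@]2(C=NC1CCCCC1)Cc1c(OC)c(OC)cc(OC)c1OC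
F7 | step 11 | {(1S,2S,4aS,8aS)-2,8a-dimethyl-5-methylidene-1-[(2,3,5,6-tetramethoxyphenyl)methyl]decahydronaphthalen-1-yl}methanol | C=C1CCC[C@@]2(C)[C@H]1CC[C@H](C)[C@@]2(CO)Cc1c(OC)c(OC)cc(OC)c1OC
F8 | step 11 | O-({(1S,2S,4aS,8aS)-2,8a-dimethyl-5-methylidene-1-[(2,3,5,6-tetramethoxyphenyl)methyl]decahydronaphthalen-1-yl}methyl) S-methyl carbonodithioate | C=C1CCC[C@@]2(C)[C@H]1CC[C@H](C)[C@@]2(COC(=S)SC)Cc1c(OC)c(OC)cc(OC)c1OC
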